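## Analysis of the target

Sideroxylonal B (22) is a 2-aryl-3,4-dihydro-2H-chromene. Its dihydropyran ring (O1, C2, C3, C4, C4a, C8a) is fused to a fully substituted phloroglucinol dialdehyde (ring A), and a second phloroglucinol dialdehyde (ring B) sits on C2. The three stereocentres are contiguous: C2 (R) carries ring B, C3 (S) an isopropyl group and C4 (S) an isobutyl group, with ring B and isopropyl cis and isopropyl and isobutyl trans. This 2,3-cis-3,4-trans pattern cannot be assumed to be the thermodynamic one, so C2 must not be allowed to equilibrate. The sensitive groups are four aryl aldehydes, five phenols and the O1–C2 bond, a benzylic aryl ether next to a trioxygenated ring that can ionise towards a quinone-methide-type cation. The difficulty is to join two hexasubstituted arenes across three crowded, adjacent stereocentres and to carry four aldehydes through that chemistry. The route rests on one feature of ring A: C8a, the carbon bearing O1, lies ortho to the C8 formyl group and para to the C6 formyl group, so the target's own aldehydes activate C8a for nucleophilic aromatic substitution.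

Chroman numbering (C2, C3, C4, C4a, C8a; ring B carbons primed) is used below for open-chain compounds as well.

## Retrosynthetic reasoning

**22 ⇒ 21.** The five O–CH3 bonds are cut last. Every methoxy group of 21 is ortho to at least one formyl group, so chelation-assisted Lewis-acid cleavage is available. The gain is that all phenols stay masked through the basic and organometallic steps. The forward step must remove five methyl groups and leave the aldehydes and the O1–C2 bond alone.

**21 ⇒ 20.** The C8a–O1 bond is cut, with fluorine placed on C8a and the oxygen kept on C2 as a secondary alcohol. Of the six ring bonds this is the only one whose formation is driven by the target's own formyl groups and touches no stereocentre. Cutting O1–C2 instead would pass through a C2 cation and lose configuration; cutting a ring C–C bond would force stereocentres to be set during ring closure. The gain is that C2, C3 and C4 can all be set on an open chain. Forward, the C2 alkoxide must attack C8a and not C5, and the C2–O bond must never break.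

**20 ⇒ 19.** The four formyl groups are traced back to dimethyl acetals. They are needed for the ring closure but cannot survive hydride or aryllithium reagents. They also cannot be introduced after the C2–O bond exists, because an electron-rich ring B would let that bond ionise under the Lewis acid of an electrophilic formylation. Each ring is therefore formylated before the carbinol is made and carried in masked form. Forward, four acetals must be hydrolysed without ionising the C2 alcohol.

**19 ⇒ 14 + 18.** The C2–C1′ bond is cut. This joins the two halves and creates C2 by addition of aryllithium 18 to the α-stereogenic aldehyde 14 under Felkin–Anh control. The alternative of making a C2 ketone and reducing it would deliver the nucleophile in the opposite role and hence the wrong epimer, so it is kept only in reserve. Forward, addition must outrun enolisation of 14 and occur on one face.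

**18 ⇒ 17 ⇒ 16 ⇒ 15.** 18 comes from 17 by lithiation of its only ring hydrogen, 17 from dialdehyde 16 by acetalisation, and 16 from symmetric 15 by two electrophilic formylations.

**14 ⇒ 13 ⇒ 12.** These are adjustments of the C2 oxidation level. Alcohol 13 arises by reductive removal of the auxiliary from 12, which cuts the N–acyl bond and returns 5.

**12 ⇒ 11 ⇒ 10.** The ring A acetals go back to formyl groups and these to the two ring C–H bonds of 10. This is done on 10 because it has no acid-labile benzylic C–O bond and its C3 centre is not enolised by a Lewis acid.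

**10 ⇒ 7 + 8.** The C4–C4a bond and the C3–H bond are cut together. Conjugate addition of aryl Grignard reagent 8 to enoyl sultam 7 gives enolate 9, and protonation then sets C4 and C3 in one operation under control of the auxiliary. Syn addition across the (E)-alkene gives the required relative configuration. 8 comes from bromide 2, made from 1 by bromination; the halogen fixes the position of the metal more surely than direct metalation of 1 would.

**7 ⇒ 4 + 5 (through 6); 4 ⇒ 3.** These are N-acylation and oxidation. Enal 3 already holds the C2–C3–C4 chain, both alkyl branches and the (E)-alkene.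

## Alternatives that were turned down

**Alternative 1:** The C2–C3 and C4–C4a bonds are cut, a formal [4+2] union of an O-aryl oxocarbenium ion with a diene.

- Forward key step: mixed acetal A2 ionises under a confined chiral Brønsted acid. Diene A3 attacks C2 with its isopropyl-bearing terminus, and the resulting allyl cation is captured by the ortho carbon of the aryloxy ring to give chroman A1. Hydrogenation, fourfold formylation and demethylation follow.
- For: two C–C bonds, the ring and all three stereocentres arise in one catalytic step with no auxiliary. On convergence and step count it is clearly stronger than the chosen route.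
- Against: four selectivities must hold at once on a stepwise cationic path. The methoxy group rather than the aryloxy group must leave A2. A3 must react at its less nucleophilic disubstituted end. The less natural 2,3-cis-3,4-trans isomer must form. An ion pair must be enantiodifferentiated. A1 must then be formylated four times while its O1–C2 bond lies between two electron-rich rings; a Lewis acid can open that bond to a quinone-methide-type cation and scramble C2.
- Comparison: the chosen route is longer and uses a stoichiometric auxiliary. In return, the formyl groups are in place before O1–C8a exists and in fact drive its formation (20 → 21), and C2 is never exposed as a cation.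

**Alternative 2:** The C4a–C5 bond is cut, so ring A is built last.

- Forward key step: ylidene keto ester A5, derived from lactone A6, is deprotonated at C4a. C4a acylates the terminal ester carbon C5, and tautomerisation gives the 5,7-dihydroxychroman A4.
- For: the stereotriad sits on a six-membered lactone with well-defined conformations. Ring A appears with free phenols, which makes its later formylation easier and saves two demethylations. On these two points it is at least as good as the chosen route.
- Against: A6 needs the same three stereocentres that 14 and 19 need, and then further steps to reach A5, so it is the longest of the options. C6 of A6 (chroman C2) is a benzylic acyloxy carbon next to a trimethoxyphenyl ring and ionises easily. The four formyl groups again come after the O1–C2 ether exists, now with both rings electron-rich.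
- Comparison: the chosen route buys both arenes (1, 15), builds no ring other than the pyran, and closes that ring under mild base with the aldehydes as activators.

**Alternative 3:** The O1–C2 and C2–C3 bonds are cut.

- Forward key step: phenol A8, with C4 already set, condenses with aldehyde A9 under a buffered silyl triflate Lewis acid. The trisubstituted alkene attacks the aryl oxocarbenium ion and proton loss gives the 3-isopropenyl chroman A7.
- For: only one stereocentre must be made beforehand, two more come from the ring closure, the phenol oxygen is present from the start so no fluorine chemistry is needed, and the sequence is short. On step economy it beats the chosen route.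
- Against: a chair-like closure normally places the C2 aryl group and the C3 side arm both pseudo-equatorial, which is 2,3-trans and the opposite of what is needed. Oxocarbenium formation from the very electron-rich A9 is reversible, so a thermodynamic product mixture is likely. A7 still needs hydrogenation and then fourfold formylation across the labile O1–C2 ether.
- Comparison: in the chosen route C2 is set under kinetic Felkin–Anh control on the open chain (14 → 19), independent of ring preferences, and the ring then closes with retention.

Key step: step 13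

Assumption: in the magnesium chelate of 7 the C3 methylene of the bornane skeleton is taken to shield the Cα-si face, so that the aryl group and then the proton enter on the Cα-re face; the sultam enantiomer that gives this sense of addition is meant.

## Steps

Step 1
Reactants: 1 1-fluoro-3,5-dimethoxybenzene
Product: 2 2-bromo-1-fluoro-3,5-dimethoxybenzene
Conditions: NBS (1.0 equiv), MeCN, 0 °C → rt
Reagents that add atoms: N-bromosuccinimide, O=C1CCC(=O)N1Br
Why: Electrophilic aromatic bromination; the carbon between F and OMe is para to one methoxy group, ortho to the other and less hindered than the carbon between the two methoxy groups, so monobromination should occur there, and one equivalent at low temperature limits dibromination.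

Step 2
Reactants: 3 (E)-5-methyl-2-(propan-2-yl)hex-2-enal
Product: 4 (E)-5-methyl-2-(propan-2-yl)hex-2-enoic acid
Conditions: NaClO2, NaH2PO4, 2-methylbut-2-ene, t-BuOH/H2O, rt
Reagents that add atoms: sodium chlorite NaClO2, [Na+].[O-]Cl=O
Why: Pinnick oxidation converts the enal into the acid without touching or isomerising the trisubstituted (E)-alkene; the alkene scavenger removes hypochlorite.

Step 3
Reactants: 4 (E)-5-methyl-2-(propan-2-yl)hex-2-enoic acid; 5 bornane-10,2-sultam, in the enantiomer that leads to the (2S,3S) acyl chain in step 4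
Product: 7 N-[(E)-5-methyl-2-(propan-2-yl)hex-2-enoyl]bornane-10,2-sultam, via acid chloride 6 (not isolated)
Conditions: (COCl)2, DMF (cat.), CH2Cl2, 0 °C → rt; then 5, NaH, toluene, 0 °C → rt
Reagents that add atoms: none
Why: Acid chloride formation and N-acylation of the sodium salt of the sultam is the standard entry to N-enoyl sultams; the (E) geometry is not affected.

Step 4
Reactants: 2 2-bromo-1-fluoro-3,5-dimethoxybenzene; 7 N-[(E)-5-methyl-2-(propan-2-yl)hex-2-enoyl]bornane-10,2-sultam
Product: 10 N-[(2S,3S)-3-(2-fluoro-4,6-dimethoxyphenyl)-5-methyl-2-(propan-2-yl)hexanoyl]bornane-10,2-sultam, via arylmagnesium chloride 8 (not isolated), via magnesium enolate 9 (not isolated)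
Conditions: 2, iPrMgCl·LiCl, THF, 0 °C → rt; CuBr·SMe2 (20 mol%), then 7, −40 → 0 °C; sat. aq NH4Cl, −78 °C
Reagents that add atoms: none
Why: Copper-catalysed 1,4-addition of an aryl Grignard reagent to an α,β-disubstituted N-enoyl sultam followed by enolate protonation, a known way to set Cβ and Cα together; bromine–magnesium exchange places the metal between F and OMe at a temperature where the ortho-fluoro Grignard reagent does not eliminate. In the chelate of the chosen enantiomer of 7 (Mg between the carbonyl and one sulfonyl oxygen, enoyl s-cis) the aryl group should add to Cβ on the Cα-re face and set C4 (S), and chelated enolate 9 should be protonated on the same face and set C3 (S). Net syn addition of aryl and H across the (E)-alkene gives the anti arrangement of isopropyl and aryl that the target requires.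

Step 5
Reactants: 10 N-[(2S,3S)-3-(2-fluoro-4,6-dimethoxyphenyl)-5-methyl-2-(propan-2-yl)hexanoyl]bornane-10,2-sultam
Product: 11 N-[(2S,3S)-3-(2-fluoro-3,5-diformyl-4,6-dimethoxyphenyl)-5-methyl-2-(propan-2-yl)hexanoyl]bornane-10,2-sultam
Conditions: Cl2CHOMe, TiCl4 (excess of each), CH2Cl2, −20 °C → rt; ice-water
Reagents that add atoms: dichloromethyl methyl ether, COC(Cl)Cl; water, O
Why: Twofold Rieche formylation; both free ring positions are ortho or para to both methoxy groups, and the first formyl group directs meta to the second site. Compound 10 has no benzylic C–O bond to ionise and its C3 centre is not enolised by the Lewis acid.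

Step 6
Reactants: 11 N-[(2S,3S)-3-(2-fluoro-3,5-diformyl-4,6-dimethoxyphenyl)-5-methyl-2-(propan-2-yl)hexanoyl]bornane-10,2-sultam
Product: 12 N-[(2S,3S)-3-[2-fluoro-4,6-dimethoxy-3,5-bis(dimethoxymethyl)phenyl]-5-methyl-2-(propan-2-yl)hexanoyl]bornane-10,2-sultam
Conditions: HC(OMe)3, MeOH, TsOH·H2O (cat.), rt; Et3N quench
Reagents that add atoms: methanol, CO; trimethyl orthoformate, COC(OC)OC
Why: Acid-catalysed acetalisation driven by the orthoformate; it protects both aldehydes from hydride and aryllithium reagents and switches off the activation of the C–F carbon until it is wanted.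

Step 7
Reactants: 12 N-[(2S,3S)-3-[2-fluoro-4,6-dimethoxy-3,5-bis(dimethoxymethyl)phenyl]-5-methyl-2-(propan-2-yl)hexanoyl]bornane-10,2-sultam
Product: 13 (2S,3S)-3-[2-fluoro-4,6-dimethoxy-3,5-bis(dimethoxymethyl)phenyl]-5-methyl-2-(propan-2-yl)hexan-1-ol
Conditions: LiAlH4, THF, 0 °C → rt
Reagents that add atoms: none
Why: Hydride cleavage of the N-acyl sultam gives the primary alcohol and returns the auxiliary; acetals and the unactivated aryl fluoride are inert, and C3 is not enolised.

Step 8
Reactants: 13 (2S,3S)-3-[2-fluoro-4,6-dimethoxy-3,5-bis(dimethoxymethyl)phenyl]-5-methyl-2-(propan-2-yl)hexan-1-ol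
Product: 14 (2S,3S)-3-[2-fluoro-4,6-dimethoxy-3,5-bis(dimethoxymethyl)phenyl]-5-methyl-2-(propan-2-yl)hexanal
Conditions: Dess–Martin periodinane, pyridine, CH2Cl2, 0 °C → rt
Reagents that add atoms: none
Why: Dess–Martin oxidation buffered with pyridine is neither acidic enough to open the acetals nor basic enough to epimerise the α-branched aldehyde at C3; 14 should be used at once.

Step 9
Reactants: 15 1,3,5-trimethoxybenzene
Product: 16 2,4,6-trimethoxybenzene-1,3-dicarbaldehyde
Conditions: Cl2CHOMe, TiCl4 (excess of each), CH2Cl2, 0 °C → rt; ice-water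
Reagents that add atoms: dichloromethyl methyl ether, COC(Cl)Cl; water, O
Why: Twofold Rieche formylation of a very electron-rich arene; excess reagent at room temperature should carry the monoaldehyde on to the dialdehyde, and the last position, flanked by two formyl-deactivated neighbours, should resist a third formylation.

Step 10
Reactants: 16 2,4,6-trimethoxybenzene-1,3-dicarbaldehyde
Product: 17 1,3,5-trimethoxy-2,4-bis(dimethoxymethyl)benzene
Conditions: HC(OMe)3, MeOH, TsOH·H2O (cat.), rt → 40 °C; Et3N quench
Reagents that add atoms: methanol, CO; trimethyl orthoformate, COC(OC)OC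
Why: Acetalisation as in step 6; the acetals tolerate n-BuLi and leave the one ring C–H, between two methoxy groups, free for lithiation.

Step 11
Reactants: 17 1,3,5-trimethoxy-2,4-bis(dimethoxymethyl)benzene; 14 (2S,3S)-3-[2-fluoro-4,6-dimethoxy-3,5-bis(dimethoxymethyl)phenyl]-5-methyl-2-(propan-2-yl)hexanal
Product: 19 (1R,2S,3S)-3-[2-fluoro-4,6-dimethoxy-3,5-bis(dimethoxymethyl)phenyl]-5-methyl-2-(propan-2-yl)-1-[2,4,6-trimethoxy-3,5-bis(dimethoxymethyl)phenyl]hexan-1-ol, via aryllithium 18 (not isolated)
Conditions: 17, n-BuLi, THF, 0 °C; then 14, −78 → −30 °C; H2O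
Reagents that add atoms: none
Why: Directed ortho-lithiation at the only ring hydrogen of 17, then addition to the α-stereogenic aldehyde under Felkin–Anh control. The large branch at C3, the carbon bearing ring A, lies anti to the incoming aryl group and the isopropyl group sits next to the carbonyl oxygen, so the hydroxyl and isopropyl groups should end up syn along the C1′–C2–C3–C4 chain, which is C2 (R). Hydride reduction of the corresponding ketone would give the other epimer by the same model, so the aryl group is the nucleophile.

Step 12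
Reactants: 19 (1R,2S,3S)-3-[2-fluoro-4,6-dimethoxy-3,5-bis(dimethoxymethyl)phenyl]-5-methyl-2-(propan-2-yl)-1-[2,4,6-trimethoxy-3,5-bis(dimethoxymethyl)phenyl]hexan-1-ol
Product: 20 5-[(1R,2S,3S)-3-(2-fluoro-3,5-diformyl-4,6-dimethoxyphenyl)-1-hydroxy-5-methyl-2-(propan-2-yl)hexyl]-2,4,6-trimethoxybenzene-1,3-dicarbaldehyde
Conditions: PPTS (cat.), acetone/H2O (10:1), 0 °C → rt
Reagents that add atoms: water, O
Why: Mild acetal hydrolysis; the aryl dimethyl acetals ionise to oxygen-stabilised cations far faster than the benzylic alcohol can lose water, and once ring B carries two formyl groups the C2–O bond should no longer ionise. The step reveals the four aldehydes and with them the activation of C8a.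

Step 13
Reactants: 20 5-[(1R,2S,3S)-3-(2-fluoro-3,5-diformyl-4,6-dimethoxyphenyl)-1-hydroxy-5-methyl-2-(propan-2-yl)hexyl]-2,4,6-trimethoxybenzene-1,3-dicarbaldehyde
Product: 21 (2R,3S,4S)-2-(3,5-diformyl-2,4,6-trimethoxyphenyl)-5,7-dimethoxy-4-(2-methylpropyl)-3-(propan-2-yl)-3,4-dihydro-2H-chromene-6,8-dicarbaldehyde
Conditions: Cs2CO3 (2 equiv), DMF (0.01 M), 4 Å molecular sieves, 0 °C → rt
Reagents that add atoms: none
Why: Intramolecular nucleophilic aromatic substitution: the C2 alkoxide adds to fluorine-bearing C8a to give a Meisenheimer-type anion delocalised into the C8 (ortho) and C6 (para) formyl groups, and loss of fluoride restores the arene. The closest known reaction type is the base-mediated cyclisation of alcohols onto ortho- and para-carbonyl-activated aryl fluorides to give chromans. The pyran ring closes by a six-membered addition–elimination at an sp2 carbon, formally 6-exo-trig, with the negative charge taken up outside the new ring. No stereocentre is formed; C2 keeps its configuration because the C2–O bond is never broken, so no benzylic cation or quinone methide can arise, and C3 and C4 are not acidic. The step needs site selectivity between C8a and C5, since both ortho carbons of C4a are activated by one ortho and one para formyl group; fluorine at C8a accelerates the addition and is by far the better leaving group than methoxide at C5. It also needs chemoselectivity against the four aldehydes: alkoxide addition to a formyl carbon is reversible, whereas fluoride loss is not, so the hemiacetal alkoxides should drain into 21. High dilution and dry conditions should suppress intermolecular substitution and attack by hydroxide.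

Step 14
Reactants: 21 (2R,3S,4S)-2-(3,5-diformyl-2,4,6-trimethoxyphenyl)-5,7-dimethoxy-4-(2-methylpropyl)-3-(propan-2-yl)-3,4-dihydro-2H-chromene-6,8-dicarbaldehyde
Product: 22 sideroxylonal B, (2R,3S,4S)-2-(3,5-diformyl-2,4,6-trihydroxyphenyl)-5,7-dihydroxy-4-(2-methylpropyl)-3-(propan-2-yl)-3,4-dihydro-2H-chromene-6,8-dicarbaldehyde
Conditions: BCl3 (excess), CH2Cl2, −78 → 0 °C; then H2O
Reagents that add atoms: none
Why: Chelation-assisted cleavage of aryl methyl ethers ortho to a carbonyl group: boron binds the formyl oxygen and the neighbouring ether oxygen, and chloride attacks the methyl carbon. All five methoxy groups have such a neighbour, while the O1–C2 bond would require substitution at a crowded secondary carbon on an electron-poor ring.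

## Compound list

1 | 1-fluoro-3,5-dimethoxybenzene | COc1cc(F)cc(OC)c1 | starting material
2 | 2-bromo-1-fluoro-3,5-dimethoxybenzene | COc1cc(OC)c(Br)c(F)c1 | intermediate
3 | (E)-5-methyl-2-(propan-2-yl)hex-2-enal | CC(C)C/C=C(\C(C)C)C=O | starting material
4 | (E)-5-methyl-2-(propan-2-yl)hex-2-enoic acid | CC(C)C/C=C(\C(C)C)C(O)=O | intermediate
5 | bornane-10,2-sultam, or 2,10-camphorsultam (one enantiomer; the SMILES of 5, 7 and 9–12 omit the stereocentres of the sultam) | CC1(C)C2CCC13CS(=O)(=O)NC3C2 | starting material
6 | (E)-5-methyl-2-(propan-2-yl)hex-2-enoyl chloride | CC(C)C/C=C(\C(C)C)C(Cl)=O | intermediate (not isolated)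
7 | N-[(E)-5-methyl-2-(propan-2-yl)hex-2-enoyl]bornane-10,2-sultam | CC1(C)C2CCC13CS(=O)(=O)N(C(=O)/C(C(C)C)=C/CC(C)C)C3C2 | intermediate
8 | (2-fluoro-4,6-dimethoxyphenyl)magnesium chloride | COc1cc(OC)c([Mg]Cl)c(F)c1 | intermediate (not isolated)
9 | chloromagnesium (Z)-enolate of 10: N-[(1Z,3S)-1-(chloromagnesiooxy)-3-(2-fluoro-4,6-dimethoxyphenyl)-5-methyl-2-(propan-2-yl)hex-1-en-1-yl]bornane-10,2-sultam | CC1(C)C2CCC13CS(=O)(=O)N(/C(O[Mg]Cl)=C(C(C)C)/[C@H](CC(C)C)c1c(F)cc(OC)cc1OC)C3C2 | intermediate (not isolated)
10 | N-[(2S,3S)-3-(2-fluoro-4,6-dimethoxyphenyl)-5-methyl-2-(propan-2-yl)hexanoyl]bornane-10,2-sultam | CC1(C)C2CCC13CS(=O)(=O)N(C(=O)[C@@H](C(C)C)[C@H](CC(C)C)c1c(F)cc(OC)cc1OC)C3C2 | intermediate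
11 | N-[(2S,3S)-3-(2-fluoro-3,5-diformyl-4,6-dimethoxyphenyl)-5-methyl-2-(propan-2-yl)hexanoyl]bornane-10,2-sultam | CC1(C)C2CCC13CS(=O)(=O)N(C(=O)[C@@H](C(C)C)[C@H](CC(C)C)c1c(F)c(C=O)c(OC)c(C=O)c1OC)C3C2 | intermediate
12 | N-[(2S,3S)-3-[2-fluoro-4,6-dimethoxy-3,5-bis(dimethoxymethyl)phenyl]-5-methyl-2-(propan-2-yl)hexanoyl]bornane-10,2-sultam | CC1(C)C2CCC13CS(=O)(=O)N(C(=O)[C@@H](C(C)C)[C@H](CC(C)C)c1c(F)c(C(OC)OC)c(OC)c(C(OC)OC)c1OC)C3C2 | intermediate
13 | (2S,3S)-3-[2-fluoro-4,6-dimethoxy-3,5-bis(dimethoxymethyl)phenyl]-5-methyl-2-(propan-2-yl)hexan-1-ol | CC(C)C[C@@H]([C@H](C(C)C)CO)c1c(OC)c(C(OC)OC)c(OC)c(C(OC)OC)c1F | intermediate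
14 | (2S,3S)-3-[2-fluoro-4,6-dimethoxy-3,5-bis(dimethoxymethyl)phenyl]-5-methyl-2-(propan-2-yl)hexanal | CC(C)C[C@@H]([C@H](C(C)C)C=O)c1c(OC)c(C(OC)OC)c(OC)c(C(OC)OC)c1F | intermediate
15 | 1,3,5-trimethoxybenzene | COc1cc(OC)cc(OC)c1 | starting material
16 | 2,4,6-trimethoxybenzene-1,3-dicarbaldehyde | COc1cc(OC)c(C=O)c(OC)c1C=O | intermediate
17 | 1,3,5-trimethoxy-2,4-bis(dimethoxymethyl)benzene | COc1cc(OC)c(C(OC)OC)c(OC)c1C(OC)OC | intermediate
18 | [2,4,6-trimethoxy-3,5-bis(dimethoxymethyl)phenyl]lithium | [Li]c1c(OC)c(C(OC)OC)c(OC)c(C(OC)OC)c1OC | intermediate (not isolated)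
19 | (1R,2S,3S)-3-[2-fluoro-4,6-dimethoxy-3,5-bis(dimethoxymethyl)phenyl]-5-methyl-2-(propan-2-yl)-1-[2,4,6-trimethoxy-3,5-bis(dimethoxymethyl)phenyl]hexan-1-ol | CC(C)C[C@@H]([C@H](C(C)C)[C@@H](O)c1c(OC)c(C(OC)OC)c(OC)c(C(OC)OC)c1OC)c1c(OC)c(C(OC)OC)c(OC)c(C(OC)OC)c1F | intermediate
20 | 5-[(1R,2S,3S)-3-(2-fluoro-3,5-diformyl-4,6-dimethoxyphenyl)-1-hydroxy-5-methyl-2-(propan-2-yl)hexyl]-2,4,6-trimethoxybenzene-1,3-dicarbaldehyde | CC(C)C[C@@H]([C@H](C(C)C)[C@@H](O)c1c(OC)c(C=O)c(OC)c(C=O)c1OC)c1c(OC)c(C=O)c(OC)c(C=O)c1F | intermediate
21 | (2R,3S,4S)-2-(3,5-diformyl-2,4,6-trimethoxyphenyl)-5,7-dimethoxy-4-(2-methylpropyl)-3-(propan-2-yl)-3,4-dihydro-2H-chromene-6,8-dicarbaldehyde (sideroxylonal B penta-O-methyl ether) | CC(C)C[C@@H]1c2c(OC)c(C=O)c(OC)c(C=O)c2O[C@@H](c2c(OC)c(C=O)c(OC)c(C=O)c2OC)[C@H]1C(C)C | intermediate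
22 | sideroxylonal B, (2R,3S,4S)-2-(3,5-diformyl-2,4,6-trihydroxyphenyl)-5,7-dihydroxy-4-(2-methylpropyl)-3-(propan-2-yl)-3,4-dihydro-2H-chromene-6,8-dicarbaldehyde | CC(C)C[C@@H]1c2c(O)c(C=O)c(O)c(C=O)c2O[C@@H](c2c(O)c(C=O)c(O)c(C=O)c2O)[C@H]1C(C)C | target

## Step count and least certain steps

Total step count: 14. Longest linear sequence: 11 steps (from 3: steps 2–8 and 11–14).

**Step 13 (key step).**
- What may go wrong: slow ring closure at a crowded secondary alkoxide while that alkoxide is held back by the four aldehydes (hemiacetal formation, then intermolecular hydride transfer), or displacement of fluorine by hydroxide from traces of water. The two ring B aldehydes are not needed for activation and only add to this load.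
- Fallback: it sets out from 16 and 14 and returns at 21.
  - 16 is acetalised with 2,2-dimethylpropane-1,3-diol (TsOH, toluene, Dean–Stark) to 2,2′-(2,4,6-trimethoxy-1,3-phenylene)bis(5,5-dimethyl-1,3-dioxane) F10.
  - F10 is lithiated as in step 11 to the aryllithium F11 and added to 14 to give the carbinol F12, with dioxanes on ring B and dimethyl acetals on ring A.
  - PPTS in wet acetone at 0 °C should open only the acyclic acetals and give the ring A dialdehyde F13.
  - In F13 only the activating aldehydes are free, so Cs2CO3, or a stronger base such as KN(SiMe3)2, can be used to close the ring to the chroman F14.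
  - Aqueous acid hydrolysis of the two dioxanes then gives 21.

**Step 4.**
- What may go wrong: low reactivity of the twisted, α-branched enoyl group towards a di-ortho-substituted aryl nucleophile, with γ-deprotonation by the Grignard reagent as a competing path. Face control may also be lost in the protonation, where allylic strain from the new C4 centre can oppose the auxiliary.
- Fallback: it sets out from 2 (through 8) and returns at 10.
  - 8 is added to acrolein to give racemic 1-(2-fluoro-4,6-dimethoxyphenyl)prop-2-en-1-ol F1.
  - Stereodivergent α-allylation of 3-methylbutanal with F1 under iridium/amine dual catalysis ([Ir(cod)Cl]2, a chiral phosphoramidite–alkene ligand, a diarylprolinol silyl ether, an acidic promoter; the catalyst pairing is chosen for the anti isomer) should give (2S,3S)-3-(2-fluoro-4,6-dimethoxyphenyl)-2-(propan-2-yl)pent-4-enal F2.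
  - Pinnick oxidation gives the acid F3.
  - Cross-metathesis with 2-methylbut-2-ene (second-generation Grubbs catalyst, RuCl2(=CHPh)(PCy3)(H2IMes)) gives the hex-4-enoic acid F4.
  - Hydrogenation over Pd/C gives (2S,3S)-3-(2-fluoro-4,6-dimethoxyphenyl)-5-methyl-2-(propan-2-yl)hexanoic acid F5.
  - Its acid chloride F6 acylates the sodium salt of 5 as in step 3 to give 10.

**Step 11.**
- What may go wrong: weak or reversed facial selectivity, because both carbon substituents at C3 are branched and their size difference decides the outcome. Enolisation of the hindered aldehyde by 18 would also erode C3.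
- Fallback: it sets out from 14 and returns at 19. The crude mixture of C2 epimers is oxidised (Dess–Martin periodinane, pyridine) to the aryl ketone F7. F7 is reduced with LiAlH4 or, if the substrate bias is small, a chiral hydride reagent. Hydride then takes the nucleophile's role, so the Felkin–Anh sense is the complement of that in the aryl addition, and whichever substituent dominates, one of the two sequences should favour 19.

**Step 12.**
- What may go wrong: ionisation of the C2 alcohol (epimerisation or elimination) while ring B is still electron-rich, in competition with acetal hydrolysis.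
- Fallback: it sets out from 16 and 14 and returns at 20.
  - The aldehydes of 16 are masked in the flask as lithium α-amino alkoxides with LiN(CH2CH2)2NMe (2 equiv) and the ring is lithiated with n-BuLi to the aryllithium F8.
  - Addition to 14 and aqueous basic work-up release the ring B aldehydes at once and give the carbinol F9, in which ring B is already electron-poor.
  - The two ring A acetals of F9 are then hydrolysed with PPTS in wet acetone to give 20.

**Step 14.**
- What may go wrong: opening of the O1–C2 bond by boron chelated between the C8 formyl oxygen and O1, which would scramble C2, or incomplete removal of the five methyl groups.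
- Fallback: it sets out from 21 and returns at 22 with no new compound (F0). The Lewis-acid cleavage is replaced by nucleophilic dealkylation at the methyl carbons with MgI2·OEt2 in toluene/THF at 60–80 °C. Each methoxy group is a vinylogous methyl ester towards iodide, whereas the secondary C2 carbon is closed to substitution.

## Further compounds

F1 | step 4 | 1-(2-fluoro-4,6-dimethoxyphenyl)prop-2-en-1-ol (racemic) | C=CC(O)c1c(F)cc(OC)cc1OC
F2 | step 4 | (2S,3S)-3-(2-fluoro-4,6-dimethoxyphenyl)-2-(propan-2-yl)pent-4-enal | C=C[C@@H]([C@H](C(C)C)C=O)c1c(F)cc(OC)cc1OC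
F3 | step 4 | (2S,3S)-3-(2-fluoro-4,6-dimethoxyphenyl)-2-(propan-2-yl)pent-4-enoic acid | C=C[C@@H]([C@H](C(C)C)C(O)=O)c1c(F)cc(OC)cc1OC
F4 | step 4 | (2S,3S)-3-(2-fluoro-4,6-dimethoxyphenyl)-5-methyl-2-(propan-2-yl)hex-4-enoic acid | CC(C)=C[C@@H]([C@H](C(C)C)C(O)=O)c1c(F)cc(OC)cc1OC
F5 | step 4 | (2S,3S)-3-(2-fluoro-4,6-dimethoxyphenyl)-5-methyl-2-(propan-2-yl)hexanoic acid | CC(C)C[C@@H]([C@H](C(C)C)C(O)=O)c1c(F)cc(OC)cc1OC
F6 | step 4 | (2S,3S)-3-(2-fluoro-4,6-dimethoxyphenyl)-5-methyl-2-(propan-2-yl)hexanoyl chloride | CC(C)C[C@@H]([C@H](C(C)C)C(Cl)=O)c1c(F)cc(OC)cc1OC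
F7 | step 11 | (2S,3S)-3-[2-fluoro-4,6-dimethoxy-3,5-bis(dimethoxymethyl)phenyl]-5-methyl-2-(propan-2-yl)-1-[2,4,6-trimethoxy-3,5-bis(dimethoxymethyl)phenyl]hexan-1-one | CC(C)C[C@@H]([C@H](C(C)C)C(=O)c1c(OC)c(C(OC)OC)c(OC)c(C(OC)OC)c1OC)c1c(OC)c(C(OC)OC)c(OC)c(C(OC)OC)c1F
F8 | step 12 | {2,4,6-trimethoxy-3,5-bis[lithiooxy(4-methylpiperazin-1-yl)methyl]phenyl}lithium | [Li]c1c(OC)c(C(O[Li])N2CCN(C)CC2)c(OC)c(C(O[Li])N2CCN(C)CC2)c1OC
F9 | step 12 | 5-[(1R,2S,3S)-3-[2-fluoro-4,6-dimethoxy-3,5-bis(dimethoxymethyl)phenyl]-1-hydroxy-5-methyl-2-(propan-2-yl)hexyl]-2,4,6-trimethoxybenzene-1,3-dicarbaldehyde | CC(C)C[C@@H]([C@H](C(C)C)[C@@H](O)c1c(OC)c(C=O)c(OC)c(C=O)c1OC)c1c(OC)c(C(OC)OC)c(OC)c(C(OC)OC)c1F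
F10 | step 13 | 2,2′-(2,4,6-trimethoxy-1,3-phenylene)bis(5,5-dimethyl-1,3-dioxane) | COc1cc(OC)c(C2OCC(C)(C)CO2)c(OC)c1C1OCC(C)(C)CO1
F11 | step 13 | [3,5-bis(5,5-dimethyl-1,3-dioxan-2-yl)-2,4,6-trimethoxyphenyl]lithium | [Li]c1c(OC)c(C2OCC(C)(C)CO2)c(OC)c(C2OCC(C)(C)CO2)c1OC
F12 | step 13 | (1R,2S,3S)-1-[3,5-bis(5,5-dimethyl-1,3-dioxan-2-yl)-2,4,6-trimethoxyphenyl]-3-[2-fluoro-4,6-dimethoxy-3,5-bis(dimethoxymethyl)phenyl]-5-methyl-2-(propan-2-yl)hexan-1-ol | CC(C)C[C@@H]([C@H](C(C)C)[C@@H](O)c1c(OC)c(C2OCC(C)(C)CO2)c(OC)c(C2OCC(C)(C)CO2)c1OC)c1c(OC)c(C(OC)OC)c(OC)c(C(OC)OC)c1F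
F13 | step 13 | 5-[(1S,2S,3R)-3-[3,5-bis(5,5-dimethyl-1,3-dioxan-2-yl)-2,4,6-trimethoxyphenyl]-3-hydroxy-1-(2-methylpropyl)-2-(propan-2-yl)propyl]-4-fluoro-2,6-dimethoxybenzene-1,3-dicarbaldehyde (same configuration as 20) | CC(C)C[C@@H]([C@H](C(C)C)[C@@H](O)c1c(OC)c(C2OCC(C)(C)CO2)c(OC)c(C2OCC(C)(C)CO2)c1OC)c1c(OC)c(C=O)c(OC)c(C=O)c1F
F14 | step 13 | (2R,3S,4S)-2-[3,5-bis(5,5-dimethyl-1,3-dioxan-2-yl)-2,4,6-trimethoxyphenyl]-5,7-dimethoxy-4-(2-methylpropyl)-3-(propan-2-yl)-3,4-dihydro-2H-chromene-6,8-dicarbaldehyde | CC(C)C[C@@H]1c2c(OC)c(C=O)c(OC)c(C=O)c2O[C@@H](c2c(OC)c(C3OCC(C)(C)CO3)c(OC)c(C3OCC(C)(C)CO3)c2OC)[C@H]1C(C)C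
F0 | step 14 | none | none
A1 | alternative 1 | 2,3-cis-3,4-trans 5,7-dimethoxy-4-(2-methylprop-1-enyl)-3-(propan-2-yl)-2-(2,4,6-trimethoxyphenyl)chroman | CC(C)=C[C@@H]1c2c(OC)cc(OC)cc2O[C@@H](c2c(OC)cc(OC)cc2OC)[C@H]1C(C)C
A2 | alternative 1 | 2-[(3,5-dimethoxyphenoxy)(methoxy)methyl]-1,3,5-trimethoxybenzene | COC(Oc1cc(OC)cc(OC)c1)c1c(OC)cc(OC)cc1OC
A3 | alternative 1 | (E)-2,6-dimethylhepta-2,4-diene | CC(C)/C=C/C=C(C)C
A4 | alternative 2 | 2,3-cis-3,4-trans 5,7-dihydroxy-4-(2-methylpropyl)-3-(propan-2-yl)-2-(2,4,6-trimethoxyphenyl)chroman | CC(C)C[C@@H]1c2c(O)cc(O)cc2O[C@@H](c2c(OC)cc(OC)cc2OC)[C@H]1C(C)C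
A5 | alternative 2 | methyl 4-[(4R,5S,6R)-4-(2-methylpropyl)-5-(propan-2-yl)-6-(2,4,6-trimethoxyphenyl)oxan-2-ylidene]-3-oxobutanoate | CC(C)C[C@@H]1CC(=CC(=O)CC(=O)OC)O[C@@H](c2c(OC)cc(OC)cc2OC)[C@H]1C(C)C
A6 | alternative 2 | (4R,5S,6R)-4-(2-methylpropyl)-5-(propan-2-yl)-6-(2,4,6-trimethoxyphenyl)oxan-2-one | CC(C)C[C@@H]1CC(=O)O[C@@H](c2c(OC)cc(OC)cc2OC)[C@H]1C(C)C
A7 | alternative 3 | 2,3-cis-3,4-trans 5,7-dimethoxy-4-(2-methylpropyl)-3-(prop-1-en-2-yl)-2-(2,4,6-trimethoxyphenyl)chroman | CC(C)C[C@@H]1c2c(OC)cc(OC)cc2O[C@@H](c2c(OC)cc(OC)cc2OC)[C@H]1C(C)=C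
A8 | alternative 3 | 2-[(4S)-2,6-dimethylhept-2-en-4-yl]-3,5-dimethoxyphenol | CC(C)C[C@@H](C=C(C)C)c1c(O)cc(OC)cc1OC
A9 | alternative 3 | 2,4,6-trimethoxybenzaldehyde | COc1cc(OC)c(C=O)c(OC)c1
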